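**The product.** E, the tris adduct, is reached from G through L and J, one Q at a time, but Friday's readings show G and L.

- Friday's: G 0.80 M; Q 2.4 M; the very flask that is asked about, followed so far
- flask: G 0.80 M; Q 2.40 M; time 1.5 h

- Friday's (time / min: G / %, L / %): 0.667: 98.6, 1.5; 1.50: 95.1, 2.0; 3.00: 93.7, 6.1; 5.00: 92.7, 9.2; 6.00: 89.7, 9.5; 8.00: 86.1, 10.5; 10.0: 83.8, 12.1

(each reading ± 1 percentage point)

* how much G there is at 1.5 h, in percent of the G charged
* how much L there is at 1.5 h, in percent of the G charged
* how much J there is at 1.5 h, in percent of the G charged
* how much E there is at 1.5 h, in percent of the G charged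



**G half-life.** In Friday's run G fell to 83.8% by 10.0 min, a reading with 1 percentage point of scatter. While c_Q stayed near its charge, G decayed in the pseudo-first-order way at 0.0177 min⁻¹. So I took 0.654 h as the G half-life, the half-life of G with c_Q held at its charge.

**Falling Q.** The asked 1.5 h is 2.29 such half-lives, which left 20.4% of G on paper with c_Q held. But c_G was charged at a third of c_Q, so the fall of c_Q counted. I guessed two Q per G lost, which put c_Q at 46.9% of its charge at the end. Using the mean level, G came to 31.1%. A second pass gave c_Q 54.1% and G 29.4%. I committed to that G, with my two Q as the weak link and the split of the rest unread.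

**The forecast.** It gave G 31%, L 16%, J 32% and E 21%, and said “the J/E split is very uncertain”.

**The flask.** At 1.5 h it held G 28.5%, L 18.7%, J 13.8%, E 7.86% and a further product, X, 31.2%.

    J → X (k = 0.0310 min⁻¹)
    G + Q → L (k = 0.00780 M⁻¹ min⁻¹)
    Q + L → J (k = 0.0170 M⁻¹ min⁻¹)
    Q + J → E (k = 0.00470 M⁻¹ min⁻¹)

**Reforged link.** With the flask's own c_Q, 56% of charge at the end, in place of my guess, the G half-life gives 28.9% of G. In the flask, E stands low partly because of the conversion of J into X, acting together with the short time. The half-life of J by that conversion alone is 0.37 h, shorter than the 1.0 h by Q + J into E alone at the charged c_Q. With the conversion of J into X struck out, the flask holds 14.3% of E instead of 7.86%, and left until 15.0 h with that conversion in place it holds 15.8%. In the flask with 0.20 M of G, c_Q stays near its charge, so the G half-life gives 20.4% of G. That flask holds 20.9%, with 87% of its Q left.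

Readings and results were computed with made-up constants, and the scatter is random.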